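**Plan**

- Retrosynthesis: the three O-benzyl bonds are cut first and the C3'=C4' double bond is taken back to the 3',4'-dihydro lactone. The O1'–C8a' bond of pyranone B is then cut (Baeyer–Villiger retron) to give a 2-(coumarin-3-yl)indan-1-one. The indanone is opened at its aryl–carbonyl bond (Friedel–Crafts), the chain at the Cα–CH2Ar bond (enolate benzylation), and pyranone A at C3=C4 and O1–C2 (Perkin-type condensation with succinic anhydride).
- Forward order: syringaldehyde is ortho-hydroxylated to the salicylaldehyde of unit A and pyranone A is closed. The 3,4-bis(benzyloxy)benzyl group is joined to the acetate carbon and the five-membered ketone ring is closed onto the arene. Oxygen insertion expands it to lactone ring B; dehydrogenation and debenzylation finish.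
- Enabling feature: in ring B the lactone oxygen O1' sits on C8a', which is para to the oxygen on C6'. Without O1', ring B is a 5,6-dioxygenated indan-1-one whose aryl carbon shifts readily from carbon to oxygen, so a plain 3,4-dioxygenated benzyl unit is a sufficient source of ring B.
- Stereochemistry: arteminorin C has no stereocentre. The single sp3 centre met on the way (C3', the indanone C2) is carried as the racemate and is erased when C3'=C4' is formed.

Key step: step 12

Remark: unprimed locants denote coumarin unit A (7-oxygenated, 6,8-dimethoxy) and primed locants unit B (6',7'-dioxygenated); 3,4-bis(benzyloxy)benzaldehyde is assumed to be purchasable, otherwise it is one benzylation away from 3,4-dihydroxybenzaldehyde.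

**Route**

Step 1
Reactants: 1 syringaldehyde
Product: 2 4-(benzyloxy)-3,5-dimethoxybenzaldehyde
Conditions: BnBr, K2CO3, DMF, 60 °C
Reagents that add atoms: benzyl bromide, BrCc1ccccc1
Why: Williamson ether synthesis, in which the acidic para-formyl phenoxide is alkylated cleanly by the benzylic bromide.

Step 2
Reactants: 2 4-(benzyloxy)-3,5-dimethoxybenzaldehyde
Product: 3 4-(benzyloxy)-2-bromo-3,5-dimethoxybenzaldehyde
Conditions: NBS, MeCN, 40 °C, dark
Reagents that add atoms: N-bromosuccinimide, O=C1CCC(=O)N1Br
Why: Electrophilic aromatic bromination, in which the two equivalent free ring positions are each ortho and para to a methoxy group, so that one bromine should enter next to the formyl group as it does in 3,4,5-trialkoxybenzaldehydes.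

Step 3
Reactants: 3 4-(benzyloxy)-2-bromo-3,5-dimethoxybenzaldehyde
Product: 4 2-[4-(benzyloxy)-2-bromo-3,5-dimethoxyphenyl]-1,3-dioxolane
Conditions: HOCH2CH2OH, pyridinium p-toluenesulfonate (cat.), toluene, reflux, Dean–Stark trap
Reagents that add atoms: ethylene glycol, OCCO
Why: Acid-catalysed acetalisation with azeotropic removal of water, which masks the aldehyde against the organolithium and the peroxide of the next step.

Step 4
Reactants: 4 2-[4-(benzyloxy)-2-bromo-3,5-dimethoxyphenyl]-1,3-dioxolane
Product: 8 4-(benzyloxy)-2-hydroxy-3,5-dimethoxybenzaldehyde, via aryllithium 5 (not isolated), via dimethyl arylboronate 6 (not isolated), via phenol dioxolane 7 (not isolated)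
Conditions: n-BuLi, THF, −78 °C; B(OMe)3, −78 °C to rt; H2O2, NaOH aq, 0 °C; then aq HCl, THF, rt
Reagents that add atoms: hydrogen peroxide, OO; water, O
Why: Bromine–lithium exchange, borylation and oxidative carbon-to-oxygen shift on boron form the standard aryl bromide to phenol sequence, and the dioxolane, hydrolysed only after excess peroxide has been destroyed, keeps the aldehyde away from butyllithium and from a Dakin oxidation.

Step 5
Reactants: 8 4-(benzyloxy)-2-hydroxy-3,5-dimethoxybenzaldehyde; 9 succinic anhydride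
Product: 10 2-[7-(benzyloxy)-6,8-dimethoxy-2-oxo-2H-chromen-3-yl]acetic acid
Conditions: Na2(O2CCH2CH2CO2) (disodium succinate, anhydrous), neat melt, 170–180 °C; then aq HCl
Reagents that add atoms: none
Why: Perkin-type condensation, in which the phenol is acylated by the anhydride, the enolised hemisuccinate adds to the ortho aldehyde and loss of water closes pyranone A with the CH2CO2H group on C3, as salicylaldehyde itself is known to do.

Step 6
Reactants: 10 2-[7-(benzyloxy)-6,8-dimethoxy-2-oxo-2H-chromen-3-yl]acetic acid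
Product: 11 tert-butyl 2-[7-(benzyloxy)-6,8-dimethoxy-2-oxo-2H-chromen-3-yl]acetate
Conditions: Cl3CC(=NH)Ot-Bu, CH2Cl2/cyclohexane, rt
Reagents that add atoms: tert-butyl 2,2,2-trichloroacetimidate, CC(C)(C)OC(=N)C(Cl)(Cl)Cl
Why: Imidate esterification, in which the acid protonates the imidate and captures the tert-butyl cation, giving an ester that can later be removed without hydroxide, which would open the lactone.

Step 7
Reactants: 12 3,4-bis(benzyloxy)benzaldehyde
Product: 13 [3,4-bis(benzyloxy)phenyl]methanol
Conditions: NaBH4, MeOH/THF, 0 °C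
Reagents that add atoms: none
Why: Borohydride reduction of an aromatic aldehyde to the benzylic alcohol.

Step 8
Reactants: 13 [3,4-bis(benzyloxy)phenyl]methanol
Product: 14 1,2-bis(benzyloxy)-4-(bromomethyl)benzene
Conditions: PBr3, Et2O, 0 °C
Reagents that add atoms: phosphorus tribromide, BrP(Br)Br
Why: Alcohol-to-bromide substitution through the phosphite ester, which is fast for an electron-rich benzylic alcohol.

Step 9
Reactants: 11 tert-butyl 2-[7-(benzyloxy)-6,8-dimethoxy-2-oxo-2H-chromen-3-yl]acetate; 14 1,2-bis(benzyloxy)-4-(bromomethyl)benzene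
Product: 16 racemic tert-butyl 3-[3,4-bis(benzyloxy)phenyl]-2-[7-(benzyloxy)-6,8-dimethoxy-2-oxo-2H-chromen-3-yl]propanoate, via lithium enolate 15 (not isolated)
Conditions: LiN(SiMe3)2, THF, −78 °C; then 14, −78 to −20 °C
Reagents that add atoms: none
Why: Ester enolate alkylation, in which the non-nucleophilic amide removes a proton from the CH2 flanked by the ester and the sp2 carbon C3 (an arylacetate-like position) and the enolate is benzylated at carbon by SN2, the new centre being formed racemic and not needed later.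

Step 10
Reactants: 16 racemic tert-butyl 3-[3,4-bis(benzyloxy)phenyl]-2-[7-(benzyloxy)-6,8-dimethoxy-2-oxo-2H-chromen-3-yl]propanoate
Product: 17 racemic 3-[3,4-bis(benzyloxy)phenyl]-2-[7-(benzyloxy)-6,8-dimethoxy-2-oxo-2H-chromen-3-yl]propanoic acid
Conditions: CF3CO2H/CH2Cl2 (1:4), rt
Reagents that add atoms: none
Why: Acidolysis of the tert-butyl ester with loss of 2-methylpropene, under which aryl benzyl ethers and the lactone should survive a short exposure.

Step 11
Reactants: 17 racemic 3-[3,4-bis(benzyloxy)phenyl]-2-[7-(benzyloxy)-6,8-dimethoxy-2-oxo-2H-chromen-3-yl]propanoic acid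
Product: 19 racemic 3-[5,6-bis(benzyloxy)-1-oxo-2,3-dihydro-1H-inden-2-yl]-7-(benzyloxy)-6,8-dimethoxy-2H-chromen-2-one, via acid chloride 18 (not isolated)
Conditions: (COCl)2, Me2NCHO (cat.), CH2Cl2, 0 °C to rt; evaporate; (CF3)2CHOH, rt
Reagents that add atoms: none
Why: Intramolecular Friedel–Crafts acylation, in which the acid chloride is activated by the strongly hydrogen-bonding fluoro alcohol and attacks the ring position para to the 3-benzyloxy group to close the five-membered ketone, without a Lewis acid that could strip the benzyl ethers.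

Step 12
Reactants: 19 racemic 3-[5,6-bis(benzyloxy)-1-oxo-2,3-dihydro-1H-inden-2-yl]-7-(benzyloxy)-6,8-dimethoxy-2H-chromen-2-one
Product: 20 racemic 7,6',7'-tris(benzyloxy)-6,8-dimethoxy-3',4'-dihydro-2H,2'H-[3,3'-bichromene]-2,2'-dione
Conditions: mCPBA, CF3CO2H (cat.), CH2Cl2, 0 °C to rt, dark
Reagents that add atoms: 3-chloroperbenzoic acid, OOC(=O)c1cccc(Cl)c1
Why: Baeyer–Villiger oxidation: the peracid adds to the indanone carbonyl (the future C2') to give the Criegee adduct, whose aryl carbon (indanone C7a, the future C8a') shifts from carbon to oxygen as 3-chlorobenzoate leaves, so that O1' ends up between C8a' and C2'. The closest known reaction type is the peracid conversion of 5-alkoxyindan-1-ones into 3,4-dihydrocoumarins. Lactone ring B thus arises by one-atom ring expansion of the five-membered ketone (five to six, through the 1,2-aryl shift) and not by cyclisation of an open chain. No stereocentre is made, and the existing C3' centre is untouched, stays racemic and disappears in step 13. The step needs migration of the aryl carbon in preference to the secondary carbon C3', which is secured by the benzyloxy group para to the migrating carbon together with the electron-poor 2-oxochromen-3-yl group on the rival carbon. It also needs the rest of the molecule to resist the peracid, which the acceptor-substituted C3=C4 bond of unit A and the aryl ethers should do at this temperature.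

Step 13
Reactants: 20 racemic 7,6',7'-tris(benzyloxy)-6,8-dimethoxy-3',4'-dihydro-2H,2'H-[3,3'-bichromene]-2,2'-dione
Product: 21 7,6',7'-tris(benzyloxy)-6,8-dimethoxy-2H,2'H-[3,3'-bichromene]-2,2'-dione
Conditions: DDQ, 1,4-dioxane, reflux
Reagents that add atoms: none
Why: Quinone dehydrogenation, in which hydride is abstracted from C4' (benzylic and para to the 7'-benzyloxy group) and the acidic C3' proton is then lost, giving the fully conjugated bicoumarin.

Step 14
Reactants: 21 7,6',7'-tris(benzyloxy)-6,8-dimethoxy-2H,2'H-[3,3'-bichromene]-2,2'-dione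
Product: 22 arteminorin C
Conditions: BCl3, C6HMe5, CH2Cl2, −78 °C; then MeOH
Reagents that add atoms: none
Why: Lewis-acid debenzylation with pentamethylbenzene as a non-basic benzyl cation trap, which at low temperature cleaves aryl benzyl ethers but should spare the two methyl ethers, both lactones and both C3=C4 bonds, which hydrogenolysis could reduce.

**Compound list**

1 | syringaldehyde (4-hydroxy-3,5-dimethoxybenzaldehyde) | COc1cc(C=O)cc(OC)c1O | starting material
2 | 4-(benzyloxy)-3,5-dimethoxybenzaldehyde | COc1cc(C=O)cc(OC)c1OCc1ccccc1 | intermediate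
3 | 4-(benzyloxy)-2-bromo-3,5-dimethoxybenzaldehyde | COc1cc(C=O)c(Br)c(OC)c1OCc1ccccc1 | intermediate
4 | 2-[4-(benzyloxy)-2-bromo-3,5-dimethoxyphenyl]-1,3-dioxolane | COc1cc(C2OCCO2)c(Br)c(OC)c1OCc1ccccc1 | intermediate
5 | [3-(benzyloxy)-6-(1,3-dioxolan-2-yl)-2,4-dimethoxyphenyl]lithium | COc1cc(C2OCCO2)c([Li])c(OC)c1OCc1ccccc1 | intermediate (not isolated)
6 | dimethyl [3-(benzyloxy)-6-(1,3-dioxolan-2-yl)-2,4-dimethoxyphenyl]boronate | COc1cc(C2OCCO2)c(B(OC)OC)c(OC)c1OCc1ccccc1 | intermediate (not isolated)
7 | 3-(benzyloxy)-6-(1,3-dioxolan-2-yl)-2,4-dimethoxyphenol | COc1cc(C2OCCO2)c(O)c(OC)c1OCc1ccccc1 | intermediate (not isolated)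
8 | 4-(benzyloxy)-2-hydroxy-3,5-dimethoxybenzaldehyde | COc1cc(C=O)c(O)c(OC)c1OCc1ccccc1 | intermediate
9 | succinic anhydride | O=C1CCC(=O)O1 | starting material
10 | 2-[7-(benzyloxy)-6,8-dimethoxy-2-oxo-2H-chromen-3-yl]acetic acid | COc1cc2cc(CC(=O)O)c(=O)oc2c(OC)c1OCc1ccccc1 | intermediate
11 | tert-butyl 2-[7-(benzyloxy)-6,8-dimethoxy-2-oxo-2H-chromen-3-yl]acetate | COc1cc2cc(CC(=O)OC(C)(C)C)c(=O)oc2c(OC)c1OCc1ccccc1 | intermediate
12 | 3,4-bis(benzyloxy)benzaldehyde | O=Cc1ccc(OCc2ccccc2)c(OCc2ccccc2)c1 | starting material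
13 | [3,4-bis(benzyloxy)phenyl]methanol | OCc1ccc(OCc2ccccc2)c(OCc2ccccc2)c1 | intermediate
14 | 1,2-bis(benzyloxy)-4-(bromomethyl)benzene | BrCc1ccc(OCc2ccccc2)c(OCc2ccccc2)c1 | intermediate
15 | lithium enolate of 11 | COc1cc2cc(C=C(O[Li])OC(C)(C)C)c(=O)oc2c(OC)c1OCc1ccccc1 | intermediate (not isolated)
16 | tert-butyl 3-[3,4-bis(benzyloxy)phenyl]-2-[7-(benzyloxy)-6,8-dimethoxy-2-oxo-2H-chromen-3-yl]propanoate (racemic) | COc1cc2cc(C(Cc3ccc(OCc4ccccc4)c(OCc4ccccc4)c3)C(=O)OC(C)(C)C)c(=O)oc2c(OC)c1OCc1ccccc1 | intermediate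
17 | 3-[3,4-bis(benzyloxy)phenyl]-2-[7-(benzyloxy)-6,8-dimethoxy-2-oxo-2H-chromen-3-yl]propanoic acid (racemic) | COc1cc2cc(C(Cc3ccc(OCc4ccccc4)c(OCc4ccccc4)c3)C(=O)O)c(=O)oc2c(OC)c1OCc1ccccc1 | intermediate
18 | 3-[3,4-bis(benzyloxy)phenyl]-2-[7-(benzyloxy)-6,8-dimethoxy-2-oxo-2H-chromen-3-yl]propanoyl chloride (racemic) | COc1cc2cc(C(Cc3ccc(OCc4ccccc4)c(OCc4ccccc4)c3)C(=O)Cl)c(=O)oc2c(OC)c1OCc1ccccc1 | intermediate (not isolated)
19 | 3-[5,6-bis(benzyloxy)-1-oxo-2,3-dihydro-1H-inden-2-yl]-7-(benzyloxy)-6,8-dimethoxy-2H-chromen-2-one (racemic) | COc1cc2cc(C3Cc4cc(OCc5ccccc5)c(OCc5ccccc5)cc4C3=O)c(=O)oc2c(OC)c1OCc1ccccc1 | intermediate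
20 | 7,6',7'-tris(benzyloxy)-6,8-dimethoxy-3',4'-dihydro-2H,2'H-[3,3'-bichromene]-2,2'-dione (racemic) | COc1cc2cc(C3Cc4cc(OCc5ccccc5)c(OCc5ccccc5)cc4OC3=O)c(=O)oc2c(OC)c1OCc1ccccc1 | intermediate
21 | 7,6',7'-tris(benzyloxy)-6,8-dimethoxy-2H,2'H-[3,3'-bichromene]-2,2'-dione | COc1cc2cc(-c3cc4cc(OCc5ccccc5)c(OCc5ccccc5)cc4oc3=O)c(=O)oc2c(OC)c1OCc1ccccc1 | intermediate
22 | arteminorin C (7,6',7'-trihydroxy-6,8-dimethoxy-2H,2'H-[3,3'-bichromene]-2,2'-dione) | COc1cc2cc(-c3cc4cc(O)c(O)cc4oc3=O)c(=O)oc2c(OC)c1O | target

**Count and risks**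

Total step count: 14. Longest linear sequence: 12 steps (steps 1 to 6 and 9 to 14, from syringaldehyde); the benzyl bromide branch (steps 7 and 8) is two steps.

The three steps most likely to fail:

Step 12. The secondary alkyl carbon could migrate in competition with the aryl carbon, or the peracid could attack through the enol at the acidic C–H next to the ketone. The fallback sets out from 10 and 12 and comes back at 21; it brings the C8a'–O1' oxygen in on the arene before ring B is closed. Dakin-type oxidation of 12 (mCPBA, CH2Cl2) should give 3,4-bis(benzyloxy)phenyl formate F1, and methanolysis (K2CO3, MeOH) 3,4-bis(benzyloxy)phenol F2. Magnesium-mediated ortho-formylation (MgCl2, Et3N, paraformaldehyde, MeCN, reflux) at the less hindered ortho position should give 4,5-bis(benzyloxy)-2-hydroxybenzaldehyde F3. A Perkin–Oglialoro condensation of F3 with acid 10 (Ac2O, Et3N, 120 °C) would then close pyranone B directly at the coumarin oxidation level and give 21.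

Step 5. Thermal decomposition in the melt and further condensation at the activated methylene of the product could leave little of the coumarin acid. The fallback sets out from 8 and comes back at 11; it attaches the acetate carbon by cross-coupling. Wittig olefination with lactonisation (Ph3P=CHCO2Et, N,N-diethylaniline, reflux) should give 7-(benzyloxy)-6,8-dimethoxy-2H-chromen-2-one F4. Bromination at the nucleophilic C3 (Br2, AcOH, rt) should give 7-(benzyloxy)-3-bromo-6,8-dimethoxy-2H-chromen-2-one F5. Palladium-catalysed coupling of F5 with the Reformatsky reagent BrZnCH2CO2t-Bu (Pd(dba)2, P(t-Bu)3, THF, rt) would then deliver 11 without passing through 10.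

Step 13. Hydride abstraction could stall, or the quinone could oxidise the benzylic positions of the benzyl ethers on prolonged heating. The fallback sets out from 20 and comes back at 21; it replaces hydride abstraction by enolate selenenylation and syn-elimination. Deprotonation at C3' (LiN(SiMe3)2, THF, −78 °C) should give the lithium enolate F6, and trapping with PhSeBr the 3'-(phenylselanyl) lactone F7. Oxidation (H2O2, pyridine, CH2Cl2, 0 °C) to the selenoxide F8 would be followed by spontaneous syn-elimination toward C4', the only position with a β-hydrogen, to give 21.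

**Further compounds**

F1 | step 12 | 3,4-bis(benzyloxy)phenyl formate | O=COc1ccc(OCc2ccccc2)c(OCc2ccccc2)c1
F2 | step 12 | 3,4-bis(benzyloxy)phenol | Oc1ccc(OCc2ccccc2)c(OCc2ccccc2)c1
F3 | step 12 | 4,5-bis(benzyloxy)-2-hydroxybenzaldehyde | O=Cc1cc(OCc2ccccc2)c(OCc2ccccc2)cc1O
F4 | step 5 | 7-(benzyloxy)-6,8-dimethoxy-2H-chromen-2-one | COc1cc2ccc(=O)oc2c(OC)c1OCc1ccccc1
F5 | step 5 | 7-(benzyloxy)-3-bromo-6,8-dimethoxy-2H-chromen-2-one | COc1cc2cc(Br)c(=O)oc2c(OC)c1OCc1ccccc1
F6 | step 13 | lithium enolate of 20 | COc1cc2cc(C3=C(O[Li])Oc4cc(OCc5ccccc5)c(OCc5ccccc5)cc4C3)c(=O)oc2c(OC)c1OCc1ccccc1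
F7 | step 13 | 7,6',7'-tris(benzyloxy)-6,8-dimethoxy-3'-(phenylselanyl)-3',4'-dihydro-2H,2'H-[3,3'-bichromene]-2,2'-dione (racemic) | COc1cc2cc(C3([Se]c4ccccc4)Cc4cc(OCc5ccccc5)c(OCc5ccccc5)cc4OC3=O)c(=O)oc2c(OC)c1OCc1ccccc1
F8 | step 13 | selenoxide of F7 (3'-(phenylseleninyl) lactone) | COc1cc2cc(C3([Se](=O)c4ccccc4)Cc4cc(OCc5ccccc5)c(OCc5ccccc5)cc4OC3=O)c(=O)oc2c(OC)c1OCc1ccccc1
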